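**Retrosynthetic overview**

1. The last bond made is the aryl ether C–O: a Mitsunobu union of bought 7-hydroxy-8-methoxycoumarin (bicycle intact) with the primary alcohol of epoxy lactone 13.
2. Key disconnection: the O1–C5 bond of the γ-butyrolactone (O1 ring oxygen, C2 carbonyl, C3 the C(OH)Me carbon, C4 CH2, C5 the CH–O carbon). Opening it gives the acyclic (R)-2-acetoxy-2-methyl acid 10, in which C5 is a plain CH2; a chiral manganese catalyst closes the ring by carboxylate-directed γ-C–H lactonization and sets C5.
3. Enabling feature: the free carboxyl (C2) lies 1,4 to the C5 methylene, the only γ-C–H in the molecule. C3 is fully substituted (no α-H, gem-disubstituent effect), C4 is β, the CH2 next to the oxirane is δ and inductively deactivated, and no tertiary alkyl C–H or C=C is present.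
4. Acid 10 comes from geraniol, which supplies all ten side-chain carbons: two Sharpless epoxidations (D-tartrate for the permanent oxirane; L-tartrate plus directed hydride opening for the tertiary carbinol) and a SeO2 oxidation of the terminal (E)-methyl to the future carboxyl.
5. Ring order: oxirane (step 1), then lactone (step 8), then coumarin attached last (step 11); a second, temporary oxirane (steps 4–5) only relays chirality to C3.

Key step: step 8

Remark 1: 7-hydroxy-8-methoxycoumarin (14) is taken as a purchasable catalogue phenol.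
Remark 2: the (S,S) antipode of the manganese catalyst is written in step 8 on the assumption that it removes the required C5 hydrogen; the (R,R) antipode is equally accessible and would be used if a test run shows the opposite sense.
Remark 3: the tartrate assignments rest on the established outcome for geraniol (L-(+)-tartrate gives the (2S,3S)-epoxide); the same face is assumed for the (E)-2-methyl-2-alkenol in step 4.

**Route**

Step 1
Reactants: 1 geraniol
Product: 2 [(2R,3R)-3-methyl-3-(4-methylpent-3-en-1-yl)oxiran-2-yl]methanol ((2R,3R)-2,3-epoxygeraniol)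
Conditions: Ti(OiPr)4 (5 mol %), D-(−)-diethyl tartrate (6 mol %), t-BuOOH, 4 Å molecular sieves, CH2Cl2, −20 °C
Reagents that add atoms: tert-butyl hydroperoxide, CC(C)(C)OO
Why: Sharpless asymmetric epoxidation of the allylic alcohol; the D-(−)-tartrate catalyst should give the (2R,3R)-oxirane (both oxirane stereocenters), and the remote trisubstituted alkene, lacking a directing hydroxyl, should stay untouched.

Step 2
Reactants: 2 (2R,3R)-2,3-epoxygeraniol
Product: 3 tert-butyl{[(2R,3R)-3-methyl-3-(4-methylpent-3-en-1-yl)oxiran-2-yl]methoxy}diphenylsilane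
Conditions: t-BuPh2SiCl, imidazole, DMF, 0 °C to rt
Reagents that add atoms: tert-butyl(chloro)diphenylsilane, CC(C)(C)[Si](Cl)(c1ccccc1)c1ccccc1
Why: Standard silyl ether formation (substitution at silicon); the group blocks hydroxyl-directed chemistry at this oxirane in step 5 and should survive SeO2, hydride, chlorite and the manganese oxidant; no stereocenter is touched.

Step 3
Reactants: 3 silyl ether
Product: 4 (2E)-5-[(2R,3R)-3-{[(tert-butyldiphenylsilyl)oxy]methyl}-2-methyloxiran-2-yl]-2-methylpent-2-en-1-ol
Conditions: SeO2 (0.3 equiv), t-BuOOH (3 equiv), CH2Cl2, 0 °C to rt, stopped at partial conversion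
Reagents that add atoms: selenium dioxide (oxygen carrier), O=[Se]=O; tert-butyl hydroperoxide (terminal oxidant), CC(C)(C)OO
Why: SeO2 allylic hydroxylation (ene reaction, then [2,3]-sigmatropic shift) should attack the (E)-methyl of the only alkene and give the (E)-allylic alcohol; no stereocenter is formed.

Step 4
Reactants: 4 (E)-allylic alcohol
Product: 5 [(2S,3S)-3-{2-[(2R,3R)-3-{[(tert-butyldiphenylsilyl)oxy]methyl}-2-methyloxiran-2-yl]ethyl}-2-methyloxiran-2-yl]methanol
Conditions: Ti(OiPr)4 (10 mol %), L-(+)-diethyl tartrate (12 mol %), t-BuOOH, 4 Å molecular sieves, CH2Cl2, −20 °C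
Reagents that add atoms: tert-butyl hydroperoxide, CC(C)(C)OO
Why: Sharpless asymmetric epoxidation of an (E)-2-methyl-2-alken-1-ol; the L-(+)-tartrate catalyst should give the (2S,3S)-oxirane, which fixes the C–O bond at the future lactone C3 under reagent control.

Step 5
Reactants: 5 bis-oxirane alcohol
Product: 6 (2R)-5-[(2R,3R)-3-{[(tert-butyldiphenylsilyl)oxy]methyl}-2-methyloxiran-2-yl]-2-methylpentane-1,2-diol
Conditions: LiBH4 (1.5 equiv), Ti(OiPr)4 (1.5 equiv), toluene/THF, 0 °C to rt
Reagents that add atoms: none
Why: Hydroxyl-directed, titanium-mediated hydride opening of a 2,3-epoxy alcohol at its secondary carbon gives the 1,2-diol; the C–O bond at the quaternary carbon is not broken, so its configuration is kept (descriptor S to R by ranking only), and the silyl-blocked oxirane has no free hydroxyl to bind titanium and should be spared.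

Step 6
Reactants: 6 diol
Product: 8 (2R)-5-[(2R,3R)-3-{[(tert-butyldiphenylsilyl)oxy]methyl}-2-methyloxiran-2-yl]-2-hydroxy-2-methylpentanoic acid, via hydroxy aldehyde 7 (not isolated)
Conditions: TEMPO (cat.), NaOCl (cat.), NaClO2, MeCN/phosphate buffer pH 6.7, 35 °C; work-up at pH 4
Reagents that add atoms: sodium chlorite, [Na+].[O-]Cl=O
Why: TEMPO/oxoammonium oxidation of the primary alcohol to aldehyde 7, then chlorite oxidation to the acid in the same pot; the tertiary hydroxyl cannot be oxidised, no alkene remains to be chlorinated, and near-neutral pH should preserve oxirane and silyl ether.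

Step 7
Reactants: 8 hydroxy acid
Product: 10 (2R)-2-acetoxy-5-[(2R,3R)-3-{[(tert-butyldiphenylsilyl)oxy]methyl}-2-methyloxiran-2-yl]-2-methylpentanoic acid, via mixed anhydride 9 (not isolated)
Conditions: Ac2O, pyridine, DMAP (cat.), CH2Cl2, rt; then H2O/THF, NaHCO3; work-up at pH 4; used without storage
Reagents that add atoms: acetic anhydride, CC(=O)OC(C)=O
Why: DMAP-catalysed acylation, the usual O-acetylation of tertiary α-hydroxy acids through the mixed anhydride, followed by hydrolysis of 9 at its unhindered acetyl carbonyl; the acetate keeps an α-hydroxy carboxylate from chelating manganese and from oxidative decarboxylation in step 8.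

Step 8
Reactants: 10 acetoxy acid
Product: 11 (3R,5R)-5-{[(2R,3R)-3-{[(tert-butyldiphenylsilyl)oxy]methyl}-2-methyloxiran-2-yl]methyl}-3-methyl-2-oxooxolan-3-yl acetate
Conditions: [Mn(CF3SO3)2((S,S)-TIPSpdp)] (2 mol %; TIPSpdp = N,N′-bis[(5-triisopropylsilyl-2-pyridyl)methyl]-2,2′-bipyrrolidine), H2O2 (1.5 equiv, syringe pump), CF3CH2OH, 0 °C
Reagents that add atoms: none
Why: The carboxylate of 10 binds divalent manganese, H2O2 is cleaved heterolytically with carboxylic-acid assistance to a pentavalent manganese oxo carboxylate, the oxo abstracts a hydrogen atom from C5 by 1,7-hydrogen transfer, and the C5 radical is captured at once by the bound carboxylate oxygen (carboxylate rebound), so no atom is added and water is the only by-product. The closest known reaction type is the manganese-catalysed, carboxylic-acid-directed γ-C(sp3)–H lactonization of aliphatic acids with H2O2 in fluorinated alcohols, which has precedent for unactivated methylenes, α-quaternary acids and N-protected α-amino acids. The lactone ring closes by inner-sphere C–O bond formation between O1 and the C5 radical (five-membered ring, formally a 5-exo capture by the tethered carboxylate). The new stereocenter C5 is set under catalyst control: the chiral ligand pocket decides which of the two diastereotopic C5–H bonds reaches the oxo and rebound should be faster than bond rotation, so oxygen enters with retention; the quaternary C3 carries two groups of similar size (Me, OAc) and should bias the choice little, as in gem-dimethyl acids. Site selectivity for C5 is secured by geometry and electronics: C5 is the only γ-methylene, C3 has no hydrogen, C4 is β to the carboxyl, the CH2 beside the oxirane is δ and inductively deactivated, and no tertiary alkyl C–H exists. Chemoselectivity is secured by the acetate, by the absence of any alkene or electron-rich arene at this stage, and by low temperature with slow peroxide addition to spare the oxirane.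

Step 9
Reactants: 11 acetoxy lactone
Product: 12 (3R,5S)-5-{[(2R,3R)-3-{[(tert-butyldiphenylsilyl)oxy]methyl}-2-methyloxiran-2-yl]methyl}-3-hydroxy-3-methyloxolan-2-one
Conditions: K2CO3 (0.3 equiv), MeOH, 0 °C
Reagents that add atoms: none
Why: Base-catalysed transesterification (Zemplén-type methanolysis); the acetate is activated by the adjacent lactone carbonyl and should cleave before the α-quaternary γ-lactone or the oxirane is attacked, and no stereocenter changes (the C5 descriptor goes from R to S only because the ranking changes with OAc to OH).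

Step 10
Reactants: 12 silyl ether lactone
Product: 13 (3R,5S)-3-hydroxy-5-{[(2R,3R)-3-(hydroxymethyl)-2-methyloxiran-2-yl]methyl}-3-methyloxolan-2-one
Conditions: Bu4NF, AcOH (1:1), THF, 0 °C to rt
Reagents that add atoms: none
Why: Fluoride-mediated desilylation; buffering with acetic acid should suppress Payne rearrangement of the liberated 2,3-epoxy alcohol and opening of the lactone.

Step 11
Reactants: 13 epoxy alcohol lactone; 14 7-hydroxy-8-methoxycoumarin
Product: 15 7-{[(2R,3R)-3-{[(2S,4R)-4-hydroxy-4-methyl-5-oxooxolan-2-yl]methyl}-3-methyloxiran-2-yl]methoxy}-8-methoxy-2H-chromen-2-one (target; hydroxyl trans to the lactone C5 side chain)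
Conditions: PPh3, diisopropyl azodicarboxylate, THF, 0 °C to rt
Reagents that add atoms: none
Why: Mitsunobu etherification; the acidic phenol (pKa about 8) should displace the activated primary carbinol, the tertiary alcohol is inert, the oxirane is not opened (as with glycidol-type alcohols), and the reacting carbon is not stereogenic.

**Compound list**

1 | geraniol | CC(C)=CCC/C(C)=C/CO | starting material
2 | [(2R,3R)-3-methyl-3-(4-methylpent-3-en-1-yl)oxiran-2-yl]methanol | OC[C@H]1O[C@]1(C)CCC=C(C)C | intermediate
3 | tert-butyl{[(2R,3R)-3-methyl-3-(4-methylpent-3-en-1-yl)oxiran-2-yl]methoxy}diphenylsilane | CC(C)(C)[Si](c1ccccc1)(c1ccccc1)OC[C@H]2O[C@]2(C)CCC=C(C)C | intermediate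
4 | (2E)-5-[(2R,3R)-3-{[(tert-butyldiphenylsilyl)oxy]methyl}-2-methyloxiran-2-yl]-2-methylpent-2-en-1-ol | CC(C)(C)[Si](c1ccccc1)(c1ccccc1)OC[C@H]2O[C@]2(C)CC/C=C(\C)CO | intermediate
5 | [(2S,3S)-3-{2-[(2R,3R)-3-{[(tert-butyldiphenylsilyl)oxy]methyl}-2-methyloxiran-2-yl]ethyl}-2-methyloxiran-2-yl]methanol | CC(C)(C)[Si](c1ccccc1)(c1ccccc1)OC[C@H]2O[C@]2(C)CC[C@@H]2O[C@@]2(C)CO | intermediate
6 | (2R)-5-[(2R,3R)-3-{[(tert-butyldiphenylsilyl)oxy]methyl}-2-methyloxiran-2-yl]-2-methylpentane-1,2-diol | CC(C)(C)[Si](c1ccccc1)(c1ccccc1)OC[C@H]2O[C@]2(C)CCC[C@@](C)(O)CO | intermediate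
7 | (2R)-5-[(2R,3R)-3-{[(tert-butyldiphenylsilyl)oxy]methyl}-2-methyloxiran-2-yl]-2-hydroxy-2-methylpentanal | CC(C)(C)[Si](c1ccccc1)(c1ccccc1)OC[C@H]2O[C@]2(C)CCC[C@@](C)(O)C=O | intermediate
8 | (2R)-5-[(2R,3R)-3-{[(tert-butyldiphenylsilyl)oxy]methyl}-2-methyloxiran-2-yl]-2-hydroxy-2-methylpentanoic acid | CC(C)(C)[Si](c1ccccc1)(c1ccccc1)OC[C@H]2O[C@]2(C)CCC[C@@](C)(O)C(=O)O | intermediate
9 | acetic (2R)-2-acetoxy-5-[(2R,3R)-3-{[(tert-butyldiphenylsilyl)oxy]methyl}-2-methyloxiran-2-yl]-2-methylpentanoic anhydride | CC(C)(C)[Si](c1ccccc1)(c1ccccc1)OC[C@H]2O[C@]2(C)CCC[C@@](C)(OC(C)=O)C(=O)OC(C)=O | intermediate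
10 | (2R)-2-acetoxy-5-[(2R,3R)-3-{[(tert-butyldiphenylsilyl)oxy]methyl}-2-methyloxiran-2-yl]-2-methylpentanoic acid | CC(C)(C)[Si](c1ccccc1)(c1ccccc1)OC[C@H]2O[C@]2(C)CCC[C@@](C)(OC(C)=O)C(=O)O | intermediate
11 | (3R,5R)-5-{[(2R,3R)-3-{[(tert-butyldiphenylsilyl)oxy]methyl}-2-methyloxiran-2-yl]methyl}-3-methyl-2-oxooxolan-3-yl acetate | CC(C)(C)[Si](c1ccccc1)(c1ccccc1)OC[C@H]2O[C@]2(C)C[C@@H]2C[C@@](C)(OC(C)=O)C(=O)O2 | intermediate
12 | (3R,5S)-5-{[(2R,3R)-3-{[(tert-butyldiphenylsilyl)oxy]methyl}-2-methyloxiran-2-yl]methyl}-3-hydroxy-3-methyloxolan-2-one | CC(C)(C)[Si](c1ccccc1)(c1ccccc1)OC[C@H]2O[C@]2(C)C[C@@H]2C[C@@](C)(O)C(=O)O2 | intermediate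
13 | (3R,5S)-3-hydroxy-5-{[(2R,3R)-3-(hydroxymethyl)-2-methyloxiran-2-yl]methyl}-3-methyloxolan-2-one | OC[C@H]1O[C@]1(C)C[C@@H]1C[C@@](C)(O)C(=O)O1 | intermediate
14 | 7-hydroxy-8-methoxycoumarin | COc1c(O)ccc2ccc(=O)oc12 | starting material
15 | 7-{[(2R,3R)-3-{[(2S,4R)-4-hydroxy-4-methyl-5-oxooxolan-2-yl]methyl}-3-methyloxiran-2-yl]methoxy}-8-methoxy-2H-chromen-2-one | COc1c(OC[C@H]2O[C@]2(C)C[C@@H]2C[C@@](C)(O)C(=O)O2)ccc2ccc(=O)oc12 | target

**Step count and risks**

Total step count: 11. Longest linear sequence: 11 steps (1 to 15); compound 14 is bought.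

Steps most likely to fail:

1. Step 8 (key step). The hydrogen abstraction may not discriminate well between the two C5 hydrogens, or the oxirane may be opened by the acidic fluorinated medium before oxidation is complete. If only the sense of induction is wrong, the other catalyst antipode is used. Otherwise the fallback is a Hofmann–Löffler–Freytag-type remote functionalisation, which is known chemistry but gives up control at C5. It sets out from 10 and comes back at 11. Acid 10 is converted (i-BuOCOCl, N-methylmorpholine, then NH3) into the primary amide F1. With PhI(OAc)2 and I2 in CH2Cl2 under visible light this forms the N-iodoamide F2, whose amidyl radical abstracts the C5 hydrogen by 1,5-transfer to give, after iodine transfer, the γ-iodo amide F3. F3 cyclises through the amide oxygen (O1–C5 bond) to the iminolactone F4, and water then hydrolyses F4 to 11 together with its C5 epimer F5, which is separated by chromatography.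

2. Step 5. Hydride may also open the silyl-protected oxirane, or attack the quaternary oxirane carbon, so chemo- or regioselectivity may be lost. The fallback sets out from 5 and comes back at 6. A titanium-mediated, hydroxyl-directed thiol opening (Ti(OiPr)4, PhSH, CH2Cl2) should give, with inversion at the secondary carbon only, the phenylthio diol F6. Desulfurisation with nickel boride (NiCl2·6H2O, NaBH4, MeOH/THF) then gives 6.

3. Step 3. Over-oxidation to the enal and slow opening of the oxirane by selenous acid may erode the material during the long reaction time. The fallback replaces allylic C–H oxidation by cleavage and olefination; it sets out from 3 and comes back at 4. Ozonolysis of the only alkene of 3 (O3, CH2Cl2/MeOH, −78 °C, then Me2S) gives the aldehyde F7. A Wittig reaction with ethyl 2-(triphenylphosphoranylidene)propanoate gives the (E)-enoate F8, and i-Bu2AlH (CH2Cl2, −78 °C) reduces F8 to 4.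

Further compounds
F1 | step 8 | (2R)-2-acetoxy-5-[(2R,3R)-3-{[(tert-butyldiphenylsilyl)oxy]methyl}-2-methyloxiran-2-yl]-2-methylpentanamide | CC(C)(C)[Si](c1ccccc1)(c1ccccc1)OC[C@H]2O[C@]2(C)CCC[C@@](C)(OC(C)=O)C(N)=O
F2 | step 8 | N-iodo derivative of amide F1 | CC(C)(C)[Si](c1ccccc1)(c1ccccc1)OC[C@H]2O[C@]2(C)CCC[C@@](C)(OC(C)=O)C(=O)NI
F3 | step 8 | γ-iodo amide (both C5 epimers) | CC(C)(C)[Si](c1ccccc1)(c1ccccc1)OC[C@H]2O[C@]2(C)CC(I)C[C@@](C)(OC(C)=O)C(N)=O
F4 | step 8 | iminolactone (2-iminooxolane, both C5 epimers) | CC(C)(C)[Si](c1ccccc1)(c1ccccc1)OC[C@H]2O[C@]2(C)CC2C[C@@](C)(OC(C)=O)C(=N)O2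
F5 | step 8 | C5 epimer of 11 | CC(C)(C)[Si](c1ccccc1)(c1ccccc1)OC[C@H]2O[C@]2(C)C[C@H]2C[C@@](C)(OC(C)=O)C(=O)O2
F6 | step 5 | 5-[(2R,3R)-3-{[(tert-butyldiphenylsilyl)oxy]methyl}-2-methyloxiran-2-yl]-2-methyl-3-(phenylsulfanyl)pentane-1,2-diol (sulfur anti to the tertiary hydroxyl) | CC(C)(C)[Si](c1ccccc1)(c1ccccc1)OC[C@H]2O[C@]2(C)CC[C@@H](Sc1ccccc1)[C@@](C)(O)CO
F7 | step 3 | 4-[(2R,3R)-3-{[(tert-butyldiphenylsilyl)oxy]methyl}-2-methyloxiran-2-yl]butanal | CC(C)(C)[Si](c1ccccc1)(c1ccccc1)OC[C@H]2O[C@]2(C)CCC=O
F8 | step 3 | ethyl (2E)-5-[(2R,3R)-3-{[(tert-butyldiphenylsilyl)oxy]methyl}-2-methyloxiran-2-yl]-2-methylpent-2-enoate | CC(C)(C)[Si](c1ccccc1)(c1ccccc1)OC[C@H]2O[C@]2(C)CC/C=C(\C)C(=O)OCC
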